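All runs stem from a simulated flask with constants of no real substance; noise was put on by code.

I began from the leftover: the starting material still unreacted in each run, which can be counted in half-lives.

| setting | dawn | spring | dusk | flask |
|---|---|---|---|---|
| starting material | 0.34 M | 0.75 M | 0.50 M | 0.50 M |
| partner | 0.75 M | 0.75 M | 1.5 M | 0.750 M |
| remark | run made earlier | run made earlier | run made earlier |  |
| time |  |  |  | 15 min |

| run | time / min | starting material / % | target / % | side product / % |
|---|---|---|---|---|
| dawn | 1.50 | 90.0 | 1.4 | 1.1 |
| dawn | 5.00 | 67.3 | 4.8 | 8.7 |
| dawn | 8.00 | 53.1 | 9.9 | 15.2 |
| dawn | 12.0 | 39.5 | 16.3 | 23.2 |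
| dawn | 20.0 | 23.6 | 25.4 | 32.2 |
| spring | 1.50 | 88.8 | 0.8 | 2.4 |
| spring | 5.00 | 63.8 | 4.4 | 15.9 |
| spring | 8.00 | 48.6 | 8.5 | 27.3 |
| spring | 12.0 | 33.5 | 12.8 | 37.8 |
| spring | 20.0 | 17.9 | 19.1 | 50.3 |
| dusk | 1.33 | 90.4 | 1.4 | 1.2 |
| dusk | 2.50 | 81.7 | 2.9 | 3.7 |
| dusk | 5.00 | 66.5 | 8.5 | 10.9 |
| dusk | 10.0 | 43.9 | 18.1 | 22.6 |
| dusk | 20.0 | 21.5 | 31.3 | 34.4 |

(readings scatter by 0.3 percentage points)

- percent here means starting material units held: one side product counts as two
- the reaction counts as stopped when no species that holds the starting material changes by six tenths of a point or more over the second half of the time

- why nothing more happens at 15 min, or that something still does (the partner has run out first / forward and back rates have come level / it is still moving / all of the starting material has reacted)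
- conversion of starting material at 15 min
- amount of target at 15 min, in percent of the starting material charged
- amount of side product at 15 min, in percent of the starting material charged
- amount of reactive form at 15 min, in percent of the starting material charged

I read the last rows first. At 20.0 min the dusk run held 21.5% of its starting material. The dawn and spring runs have half of dusk's [partner], and interpolated to the [starting material] of 0.50 M shared by dusk and my flask, they gave 21.4%. That was a gap of 0.10 percentage points against a scatter of 0.3 points, so I took dusk's curve to stand for the flask's starting material.

Then I read down the dusk column. From 5.00 min to 10.0 min the half-life was 8.35 min. From 10.0 min to 20.0 min, the span holding the asked time, it was 9.71 min, which is longer. This is the late half-life, the time in which the starting material halves at the pace read between a run's last two readings.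

From 10.0 min to 15 min lie 0.515 late half-lives, which by my reckoning left 30.7%, a conversion of 69.3%. Counted back over the second half of the time, that meant a fall of 22 points, so I judged the flask still moving.

The forecast, with “I interpolate at 15 min between dawn and spring”, said it is still moving: conversion 70%, target 18%, side product 34%, reactive form 18%.

The flask gave it is still moving: conversion 70.4%, target 17.8%, side product 34.9%, reactive form 17.7%.

    starting material + reactive form → side product (k = 0.278 /M/min)
    2 partner → homo dimer (k = 0.0221 /M/min)
    starting material ⇌ reactive form (K = 1.69, k = 0.0737 /min)
    partner + reactive form → target (k = 0.134 /M/min)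

In the flask, reactive form went to target at 0.89 times its rate to side product at 4.66 min, and at 1.4 times at 15.0 min, 1.06 late half-lives later. Side product still stood above target at the end. Its 34.9% moved 5 points in the flask stopped at 12.0 min or 19.1 min, or charged with 0.392 M or 0.629 M of starting material, and a change of that size is what it would take to part from the forecast.

The neighbour flask with 3.0 M of partner keeps the charge of starting material, so the same count gives 30.7% left. Computed, that neighbour held 30.5% of starting material, with target at 32.9%.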